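The readings were computed for an exercise; noise was put on by code.

Set Thursday's beside the grey run. They look nearly alike, with E at 1.20 against 1.14 per Q charged, but the grey run was last read at 6.00 d and Thursday's stands for 12 d, twice as long. Wednesday's has 0.800, which makes E the limiting reagent.

common to all: Q 1.4 M

| flask | E | J | remark | time |
|---|---|---|---|---|
| grey | 1.6 M | 0.42 M | run made earlier |  |
| teal | 2.1 M | 0.42 M | run made earlier |  |
| Thursday's | 1.68 M | 0.420 M |  | 12 d |
| Wednesday's | 1.12 M | 0.420 M |  | 12 d |

| run | time / d | D / % | L / % | Q / % |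
|---|---|---|---|---|
| grey | 0.500 | 0.8 | 0.3 | 90.6 |
| grey | 0.833 | 0.3 | 0.9 | 86.5 |
| grey | 1.67 | 2.1 | 0.7 | 72.4 |
| grey | 3.00 | 3.4 | 2.2 | 61.6 |
| grey | 6.00 | 9.1 | 3.9 | 46.9 |
| teal | 0.500 | 0 | 0.1 | 88.4 |
| teal | 0.833 | 2.1 | 0 | 79.9 |
| teal | 1.67 | 1.9 | 2.3 | 68.2 |
| teal | 3.00 | 6.7 | 4.9 | 52.6 |
| teal | 6.00 | 8.2 | 11.2 | 34.5 |

(readings scatter by 1 percentage point)

1. which of these holds the largest part of the Q at the end of Thursday's (Z / D / L / Q)
2. which of these holds the largest part of the Q at the end of Wednesday's (Z / D / L / Q)
3. how much D is there at the end of Wednesday's, in percent of the Q charged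

- the analysis behind the earlier runs scatters by 1 percentage point, standard deviation

We take Z as what is not Q, D or L. If Q goes to Z and Z goes to D, each step first order in E and with no other way out of Z, E cancels when one rate is divided by the other, so Z against Q follows one curve, however much E is charged and however long the flask stands. The last readings give:

grey: Z/Q = 40.1% / 46.9% = 0.855

teal: Z/Q = 46.1% / 34.5% = 1.34

between them: 43.2%

This reading is the crossing share, the fraction of the Q charged still left when Z equals Q. The grey run had not reached it at its last reading.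

Where a flask ends needs the E taken up per Q lost, u, counted as Z plus twice D plus three times L. It reads 1.32 in grey and 1.47 in teal, mean 1.39. With e the E charged per Q, a = e − u and F = exp(−aκt), second-order loss of Q gives q = aF/(e − uF). The two runs give κ = 0.190 d⁻¹ and 0.198 d⁻¹, mean 0.194 d⁻¹.

Thursday's: q = 30.8%

Wednesday's: q = 49.8%

So we expect Thursday's to pass the crossing share and end with Z ahead, and Wednesday's to stop short of it with Q ahead. The curve covers Z and not D, so for D in Wednesday's we make a rough guess: if D went with Q as it did in the grey readings, Wednesday's q gives 7.99%.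

The forecast names Z for Thursday's, Q for Wednesday's and 8% of D, within 6% to 10.5%: “Q's loss fits a rate first order in Q and in free E”.

    E + D → L (k = 0.0120 M⁻¹ h⁻¹)
    E + Z → D (k = 0.00510 M⁻¹ h⁻¹)
    Q + E → Z (k = 0.00550 M⁻¹ h⁻¹)
    D + J → G (k = 0.0160 M⁻¹ h⁻¹)

Wednesday's ends with 4.51% of D, and Q holds most of the charge, while Z holds most in Thursday's. In Wednesday's at 2.49 d, D was used in the step to G at 0.78 of the rate of its step to L. Wednesday's Q ends at 48.8%, above the crossing share of 43.2%, and Thursday's at 34%, below it. The flask like Wednesday's but with 0.56 M of Q ends with Q at 30.6%, also below it, and there Z holds most, at 37.8%.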